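**Retrosynthetic overview**
1. Target 33 ⇐ tris-silyl ether 32. C9'–C10' is cut to allylic bromide 26 plus prenyl phenyl sulfone 29, and C7'=C8' is cut (stabilised Wittig) to aldehyde 23.
2. C5'–C6' and both carbinol centres ⇐ Evans syn-glycolate aldol of enal 14 with (R)-imide 18. Enal 14 ⇐ SeO2 oxidation of the E-methyl on C4' of chromene 12.
3. Pyran ring B is the only ring made (benzene ring A is bought); it is closed across C3=C4 by ring-closing metathesis of diene 11.
4. 11 ⇐ (S)-linalool 1 + 5-bromo-2-fluoro-3-methylbenzaldehyde 2: SNAr (O1–C8a bond, retention), Wittig methylenation, Br → OH, silylation.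
5. Feature used: the quaternary stereocentre C2, with its bonds to O1, CH3, C3 and the C1'–C4' homoprenyl arm, is the carbinol carbon of (S)-linalool; C3=C4 is a cis styrenyl alkene inside ring B, formed from a C2-vinyl and an aryl-vinyl group.

Key step: step 5

Remark: the side chain is numbered C1'–C12' outward from C2 (target = 2S,5'S,6'S, syn-diol); it is assumed that (S)-(+)-linalool is bought in high enantiomeric purity, because its ee becomes the ee at C2.
Abbreviations: TBS = tert-butyldimethylsilyl; Chr = (S)-6-(TBSO)-2,8-dimethyl-2H-chromen-2-yl.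

**Step 1**
Reactants: 1 (S)-(+)-linalool; 2 5-bromo-2-fluoro-3-methylbenzaldehyde
Product: 4 (S)-5-bromo-2-[(3,7-dimethylocta-1,6-dien-3-yl)oxy]-3-methylbenzaldehyde, via potassium (S)-linalyl oxide 3 (not isolated)
Conditions: KH (1.2 equiv), 1 (1.3 equiv), THF, 0 °C; then 2, THF–DMPU, 0 °C → rt; NH4Cl work-up, Et3N-washed silica
Reagents that add atoms: none
Why: Nucleophilic aromatic substitution (addition–elimination through a Meisenheimer adduct) at the fluoride activated by the ortho-formyl and para-bromo groups; the tertiary alkoxide has no carbinol hydrogen and cannot reduce the aldehyde, and since only the O–H bond of linalool is broken the stereocentre is carried over with retention.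

**Step 2**
Reactants: 4; 5 methyltriphenylphosphonium bromide
Product: 7 (S)-5-bromo-2-[(3,7-dimethylocta-1,6-dien-3-yl)oxy]-1-methyl-3-vinylbenzene, via methylenetriphenylphosphorane 6 (not isolated)
Conditions: 5, KOt-Bu, THF, 0 °C; then 4, 0 °C → rt
Reagents that add atoms: none
Why: Wittig methylenation of a non-enolisable aryl aldehyde with the unstabilised ylide, in a basic medium that leaves the acid-labile tertiary allylic aryl ether intact.

**Step 3**
Reactants: 7
Product: 10 (S)-4-[(3,7-dimethylocta-1,6-dien-3-yl)oxy]-3-methyl-5-vinylphenol, via aryllithium 8 (not isolated), via dimethyl arylboronate 9 (not isolated)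
Conditions: n-BuLi (1.05 equiv), THF, −78 °C; B(OMe)3, −78 → 0 °C; then aq. NaOH, 30% H2O2, 0 °C; neutral work-up
Reagents that add atoms: hydrogen peroxide, OO
Why: Bromine–lithium exchange at −78 °C outruns addition of n-BuLi to the styrene, the aryllithium is trapped as the borate, and alkaline H2O2 oxidises the C–B bond by 1,2-aryl shift to oxygen without touching the unactivated alkenes or the ether.

**Step 4**
Reactants: 10
Product: 11 (S)-tert-butyl{4-[(3,7-dimethylocta-1,6-dien-3-yl)oxy]-3-methyl-5-vinylphenoxy}dimethylsilane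
Conditions: TBSCl, imidazole, DMF, 0 °C → rt
Reagents that add atoms: tert-butyldimethylsilyl chloride, CC(C)(C)[Si](C)(C)Cl
Why: Imidazole-promoted silylation of the phenol masks the oxidation-prone hydroquinone mono-ether for the metathesis and the later oxidations.

**Step 5**
Reactants: 11
Product: 12 (S)-tert-butyl{[2,8-dimethyl-2-(4-methylpent-3-en-1-yl)-2H-chromen-6-yl]oxy}dimethylsilane
Conditions: second-generation Grubbs catalyst RuCl2(=CHPh)(H2IMes)(PCy3) (5 mol %), CH2Cl2 (0.01 M), 40 °C, Ar sparge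
Reagents that add atoms: none
Why: Ring-closing olefin metathesis (Chauvin mechanism), the closest known reaction type being closure of 2-vinylphenyl allyl ethers to 2H-chromenes: the ruthenium benzylidene exchanges onto the unhindered styrene CH=CH2, the aryl-alkylidene undergoes intramolecular [2+2] cycloaddition with the vinyl group on the quaternary carbon, and cycloreversion of the ruthenacyclobutane releases the product while Ru=CH2 carries the chain with loss of ethylene. Pyran ring B closes in a six-membered mode by forming C3=C4 between the two former vinyl CH carbons, and the ring enforces the cis alkene. No stereocentre is created, and C2 keeps the (S) configuration of linalool because none of its four bonds (to O1, CH3, C3, C1') is touched. The step needs chemoselectivity for six-ring closure over cyclopentene formation between the C2-vinyl group and the C3'=C4' alkene (loss of isobutene); this should be secured because the catalyst loads on the styrene and not on the vinyl group next to the quaternary carbon, and because the trisubstituted alkene reacts slowly. High dilution and removal of ethylene suppress cross-metathesis and drive the closure.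

**Step 6**
Reactants: 12
Product: 13 (2E)-5-Chr-2-methylpent-2-en-1-ol
Conditions: SeO2 (0.3 equiv), t-BuOOH (3 equiv), salicylic acid (cat.), CH2Cl2, 0 °C → rt, dark; stopped at partial conversion, 12 recycled
Reagents that add atoms: tert-butyl hydroperoxide, CC(C)(C)OO (its oxygen is relayed through the SeO2 catalyst, O=[Se]=O)
Why: SeO2-catalysed allylic oxidation (ene reaction then [2,3]-sigmatropic shift) attacks the more substituted end of the only trisubstituted alkene and selects the methyl trans to the chain, giving the E-allylic alcohol; the ring alkene has no allylic hydrogen.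

**Step 7**
Reactants: 13
Product: 14 (2E)-5-Chr-2-methylpent-2-enal
Conditions: activated MnO2 (excess), CH2Cl2, rt
Reagents that add atoms: none
Why: MnO2 oxidises allylic alcohols chemoselectively to enals without E/Z isomerisation, and any enal already formed in step 6 converges here.

**Step 8**
Reactants: 15 (tert-butyldimethylsilyloxy)acetic acid; 16 (R)-4-benzyl-2-oxazolidinone
Product: 18 (R)-4-benzyl-3-[2-(tert-butyldimethylsilyloxy)acetyl]oxazolidin-2-one, via mixed pivalic anhydride 17 (not isolated)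
Conditions: pivaloyl chloride, Et3N, THF, −20 °C; then LiCl, 16, −20 °C → rt
Reagents that add atoms: none
Why: N-Acylation of the oxazolidinone through the mixed pivalic anhydride, attack occurring at the less hindered glycolyl carbonyl.

**Step 9**
Reactants: 18 (1.3 equiv); 14
Product: 20 (R)-4-benzyl-3-[(2R,3S,4E)-2-(TBSO)-7-Chr-3-hydroxy-4-methylhept-4-enoyl]oxazolidin-2-one, via dibutylboron Z-enolate 19 (not isolated)
Conditions: Bu2BOTf, Et3N, CH2Cl2, −78 → 0 °C; 14, −78 → 0 °C; then NaH2PO4/Na2HPO4 buffer (pH 7), MeOH, 30% H2O2, 0 °C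
Reagents that add atoms: none
Why: Evans syn-aldol, in which the Z-boron enolate reacts through a Zimmerman–Traxler chair with one enolate face blocked by the benzyl group of the (R)-auxiliary, so C5' and C6' are set together as the 2,3-syn (2R,3S) adduct, which corresponds to (5'S,6'S) in the target.

**Step 10**
Reactants: 20
Product: 21 (R)-4-benzyl-3-[(2R,3S,4E)-2,3-bis(TBSO)-7-Chr-4-methylhept-4-enoyl]oxazolidin-2-one
Conditions: TBSOTf, 2,6-lutidine, CH2Cl2, −78 → 0 °C
Reagents that add atoms: tert-butyldimethylsilyl trifluoromethanesulfonate, CC(C)(C)[Si](C)(C)OS(=O)(=O)C(F)(F)F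
Why: Silyl triflate/lutidine silylation of the hindered secondary aldol hydroxyl prevents retro-aldol cleavage and gives uniform fluoride-labile protection.

**Step 11**
Reactants: 21
Product: 22 (2S,3S,4E)-2,3-bis(TBSO)-7-Chr-4-methylhept-4-en-1-ol
Conditions: LiBH4, MeOH (1 equiv), THF, 0 °C
Reagents that add atoms: none
Why: Reductive cleavage of the N-acyloxazolidinone by LiBH4 at the exocyclic carbonyl releases the primary alcohol and the auxiliary without touching the stereocentres.

**Step 12**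
Reactants: 22
Product: 23 (2R,3S,4E)-2,3-bis(TBSO)-7-Chr-4-methylhept-4-enal
Conditions: Dess–Martin periodinane, CH2Cl2, 0 °C → rt; used crude
Reagents that add atoms: none
Why: Dess–Martin oxidation under near-neutral conditions should give the α-silyloxy aldehyde without epimerisation at C6'.

**Step 13**
Reactants: 23
Product: 24 ethyl (2E,4S,5S,6E)-4,5-bis(TBSO)-9-Chr-2,6-dimethylnona-2,6-dienoate
Conditions: Ph3P=C(CH3)CO2Et (2 equiv), CH2Cl2, rt → 40 °C
Reagents that add atoms: ethyl 2-(triphenylphosphoranylidene)propanoate, CCOC(=O)C(C)=P(c1ccccc1)(c1ccccc1)c1ccccc1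
Why: Wittig olefination with the stabilised, non-basic α-methyl ylide gives the E-trisubstituted enoate with the methyl cis to C6', as the target requires, and does not epimerise the α-stereocentre.

**Step 14**
Reactants: 24
Product: 25 (2E,4S,5S,6E)-4,5-bis(TBSO)-9-Chr-2,6-dimethylnona-2,6-dien-1-ol
Conditions: i-Bu2AlH (2.5 equiv), CH2Cl2, −78 °C; aq. KNaC4H4O6 work-up
Reagents that add atoms: none
Why: 1,2-Reduction of the conjugated ester by i-Bu2AlH gives the allylic alcohol without conjugate reduction or loss of alkene geometry.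

**Step 15**
Reactants: 25
Product: 26 (2E,4S,5S,6E)-1-bromo-4,5-bis(TBSO)-9-Chr-2,6-dimethylnona-2,6-diene
Conditions: CBr4, PPh3, 2,6-lutidine (buffer), CH2Cl2, −20 → 0 °C; used at once
Reagents that add atoms: carbon tetrabromide, BrC(Br)(Br)Br
Why: Appel bromination replaces the primary allylic hydroxyl by SN2 displacement of the oxyphosphonium group without allylic transposition and leaves the silyl ethers untouched.

**Step 16**
Reactants: 27 sodium benzenesulfinate; 28 1-bromo-3-methylbut-2-ene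
Product: 29 [(3-methylbut-2-en-1-yl)sulfonyl]benzene
Conditions: DMF, rt
Reagents that add atoms: none
Why: S-Alkylation of the ambident sulfinate anion by the primary allylic bromide (SN2) gives the prenyl sulfone.

**Step 17**
Reactants: 29; 26
Product: 31 (6E,8S,9S,10E)-8,9-bis(TBSO)-13-Chr-2,6,10-trimethyl-4-(phenylsulfonyl)trideca-2,6,10-triene (both epimers at C4), via lithiated sulfone 30 (not isolated)
Conditions: 29, n-BuLi, THF–DMPU, −78 °C; then 26, −78 → −40 °C
Reagents that add atoms: none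
Why: Alkylation of the α-sulfonyl allyl carbanion occurs at the carbon next to sulfur and by SN2 at the primary allylic bromide, forming C9'–C10' with both trisubstituted alkenes fixed in position and geometry.

**Step 18**
Reactants: 31
Product: 32 (6E,8S,9S,10E)-8,9-bis(TBSO)-13-Chr-2,6,10-trimethyltrideca-2,6,10-triene
Conditions: PdCl2(dppp) (5–10 mol %), LiEt3BH (2.5 equiv), THF, 0 °C
Reagents that add atoms: none
Why: Palladium-catalysed reductive desulfonylation of the allylic sulfone, in which ionisation to a π-allyl palladium complex and hydride delivery to the less substituted terminus C10' leave the C11'=C12' alkene in place and remove the sulfone-bearing stereocentre.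

**Step 19**
Reactants: 32
Product: 33 (S)-2-[(3E,5S,6S,7E)-5,6-dihydroxy-4,8,12-trimethyltrideca-3,7,11-trien-1-yl]-2,8-dimethyl-2H-chromen-6-ol
Conditions: Bu4NF (5 equiv), AcOH (5 equiv), THF, 0 °C → rt, Ar, dark
Reagents that add atoms: none
Why: Fluoride-mediated cleavage of the three Si–O bonds under buffered conditions frees the phenol and the diol without acid that could ionise the bis-allylic diol or air oxidation of the phenoxide.

**Compound list**
1 | (S)-(+)-linalool, (S)-3,7-dimethylocta-1,6-dien-3-ol | CC(C)=CCC[C@@](O)(C)C=C | starting material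
2 | 5-bromo-2-fluoro-3-methylbenzaldehyde | Cc1cc(Br)cc(C=O)c1F | starting material
3 | potassium (S)-3,7-dimethylocta-1,6-dien-3-olate | CC(C)=CCC[C@@]([O-])(C)C=C.[K+] | intermediate
4 | (S)-5-bromo-2-[(3,7-dimethylocta-1,6-dien-3-yl)oxy]-3-methylbenzaldehyde | CC(C)=CCC[C@@](Oc1c(C)cc(Br)cc1C=O)(C)C=C | intermediate
5 | methyltriphenylphosphonium bromide | C[P+](c1ccccc1)(c1ccccc1)c1ccccc1.[Br-] | starting material
6 | methylenetriphenylphosphorane | C=P(c1ccccc1)(c1ccccc1)c1ccccc1 | intermediate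
7 | (S)-5-bromo-2-[(3,7-dimethylocta-1,6-dien-3-yl)oxy]-1-methyl-3-vinylbenzene | CC(C)=CCC[C@@](Oc1c(C)cc(Br)cc1C=C)(C)C=C | intermediate
8 | (S)-{4-[(3,7-dimethylocta-1,6-dien-3-yl)oxy]-3-methyl-5-vinylphenyl}lithium | CC(C)=CCC[C@@](Oc1c(C)cc([Li])cc1C=C)(C)C=C | intermediate
9 | dimethyl (S)-{4-[(3,7-dimethylocta-1,6-dien-3-yl)oxy]-3-methyl-5-vinylphenyl}boronate | CC(C)=CCC[C@@](Oc1c(C)cc(B(OC)OC)cc1C=C)(C)C=C | intermediate
10 | (S)-4-[(3,7-dimethylocta-1,6-dien-3-yl)oxy]-3-methyl-5-vinylphenol | CC(C)=CCC[C@@](Oc1c(C)cc(O)cc1C=C)(C)C=C | intermediate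
11 | (S)-tert-butyl{4-[(3,7-dimethylocta-1,6-dien-3-yl)oxy]-3-methyl-5-vinylphenoxy}dimethylsilane | CC(C)=CCC[C@@](Oc1c(C)cc(O[Si](C)(C)C(C)(C)C)cc1C=C)(C)C=C | intermediate
12 | (S)-tert-butyl{[2,8-dimethyl-2-(4-methylpent-3-en-1-yl)-2H-chromen-6-yl]oxy}dimethylsilane | CC(C)=CCC[C@@]1(C)C=Cc2cc(O[Si](C)(C)C(C)(C)C)cc(C)c2O1 | intermediate
13 | (2E)-5-Chr-2-methylpent-2-en-1-ol | OC/C(C)=C/CC[C@@]1(C)C=Cc2cc(O[Si](C)(C)C(C)(C)C)cc(C)c2O1 | intermediate
14 | (2E)-5-Chr-2-methylpent-2-enal | O=C/C(C)=C/CC[C@@]1(C)C=Cc2cc(O[Si](C)(C)C(C)(C)C)cc(C)c2O1 | intermediate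
15 | (tert-butyldimethylsilyloxy)acetic acid | CC(C)(C)[Si](C)(C)OCC(=O)O | starting material
16 | (R)-4-benzyl-2-oxazolidinone | O=C1N[C@H](Cc2ccccc2)CO1 | starting material
17 | (tert-butyldimethylsilyloxy)acetic pivalic anhydride | CC(C)(C)[Si](C)(C)OCC(=O)OC(=O)C(C)(C)C | intermediate
18 | (R)-4-benzyl-3-[2-(tert-butyldimethylsilyloxy)acetyl]oxazolidin-2-one | CC(C)(C)[Si](C)(C)OCC(=O)N1[C@H](Cc2ccccc2)COC1=O | intermediate
19 | dibutylboron (Z)-enolate of 18 | CCCCB(CCCC)O/C(=C\O[Si](C)(C)C(C)(C)C)N1[C@H](Cc2ccccc2)COC1=O | intermediate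
20 | (R)-4-benzyl-3-[(2R,3S,4E)-2-(TBSO)-7-Chr-3-hydroxy-4-methylhept-4-enoyl]oxazolidin-2-one | O=C1OC[C@@H](Cc2ccccc2)N1C(=O)[C@H](O[Si](C)(C)C(C)(C)C)[C@@H](O)/C(C)=C/CC[C@@]3(C)C=Cc4cc(O[Si](C)(C)C(C)(C)C)cc(C)c4O3 | intermediate
21 | (R)-4-benzyl-3-[(2R,3S,4E)-2,3-bis(TBSO)-7-Chr-4-methylhept-4-enoyl]oxazolidin-2-one | O=C1OC[C@@H](Cc2ccccc2)N1C(=O)[C@H](O[Si](C)(C)C(C)(C)C)[C@@H](O[Si](C)(C)C(C)(C)C)/C(C)=C/CC[C@@]3(C)C=Cc4cc(O[Si](C)(C)C(C)(C)C)cc(C)c4O3 | intermediate
22 | (2S,3S,4E)-2,3-bis(TBSO)-7-Chr-4-methylhept-4-en-1-ol | OC[C@H](O[Si](C)(C)C(C)(C)C)[C@@H](O[Si](C)(C)C(C)(C)C)/C(C)=C/CC[C@@]1(C)C=Cc2cc(O[Si](C)(C)C(C)(C)C)cc(C)c2O1 | intermediate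
23 | (2R,3S,4E)-2,3-bis(TBSO)-7-Chr-4-methylhept-4-enal | O=C[C@H](O[Si](C)(C)C(C)(C)C)[C@@H](O[Si](C)(C)C(C)(C)C)/C(C)=C/CC[C@@]1(C)C=Cc2cc(O[Si](C)(C)C(C)(C)C)cc(C)c2O1 | intermediate
24 | ethyl (2E,4S,5S,6E)-4,5-bis(TBSO)-9-Chr-2,6-dimethylnona-2,6-dienoate | CCOC(=O)/C(C)=C/[C@H](O[Si](C)(C)C(C)(C)C)[C@@H](O[Si](C)(C)C(C)(C)C)/C(C)=C/CC[C@@]1(C)C=Cc2cc(O[Si](C)(C)C(C)(C)C)cc(C)c2O1 | intermediate
25 | (2E,4S,5S,6E)-4,5-bis(TBSO)-9-Chr-2,6-dimethylnona-2,6-dien-1-ol | OC/C(C)=C/[C@H](O[Si](C)(C)C(C)(C)C)[C@@H](O[Si](C)(C)C(C)(C)C)/C(C)=C/CC[C@@]1(C)C=Cc2cc(O[Si](C)(C)C(C)(C)C)cc(C)c2O1 | intermediate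
26 | (2E,4S,5S,6E)-1-bromo-4,5-bis(TBSO)-9-Chr-2,6-dimethylnona-2,6-diene | BrC/C(C)=C/[C@H](O[Si](C)(C)C(C)(C)C)[C@@H](O[Si](C)(C)C(C)(C)C)/C(C)=C/CC[C@@]1(C)C=Cc2cc(O[Si](C)(C)C(C)(C)C)cc(C)c2O1 | intermediate
27 | sodium benzenesulfinate | [Na+].[O-]S(=O)c1ccccc1 | starting material
28 | 1-bromo-3-methylbut-2-ene | CC(C)=CCBr | starting material
29 | [(3-methylbut-2-en-1-yl)sulfonyl]benzene | CC(C)=CCS(=O)(=O)c1ccccc1 | intermediate
30 | [3-methyl-1-(phenylsulfonyl)but-2-en-1-yl]lithium | CC(C)=CC([Li])S(=O)(=O)c1ccccc1 | intermediate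
31 | (6E,8S,9S,10E)-8,9-bis(TBSO)-13-Chr-2,6,10-trimethyl-4-(phenylsulfonyl)trideca-2,6,10-triene, both C4 epimers | CC(C)=CC(S(=O)(=O)c1ccccc1)C/C(C)=C/[C@H](O[Si](C)(C)C(C)(C)C)[C@@H](O[Si](C)(C)C(C)(C)C)/C(C)=C/CC[C@@]1(C)C=Cc2cc(O[Si](C)(C)C(C)(C)C)cc(C)c2O1 | intermediate
32 | (6E,8S,9S,10E)-8,9-bis(TBSO)-13-Chr-2,6,10-trimethyltrideca-2,6,10-triene | CC(C)=CCC/C(C)=C/[C@H](O[Si](C)(C)C(C)(C)C)[C@@H](O[Si](C)(C)C(C)(C)C)/C(C)=C/CC[C@@]1(C)C=Cc2cc(O[Si](C)(C)C(C)(C)C)cc(C)c2O1 | intermediate
33 | (S)-2-[(3E,5S,6S,7E)-5,6-dihydroxy-4,8,12-trimethyltrideca-3,7,11-trien-1-yl]-2,8-dimethyl-2H-chromen-6-ol | CC(C)=CCC/C(C)=C/[C@H](O)[C@@H](O)/C(C)=C/CC[C@@]1(C)C=Cc2cc(O)cc(C)c2O1 | target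

**Step count**
Total: 19 steps. Longest linear sequence: 17 steps (1–7, 9–15, 17–19); steps 8 and 16 prepare the imide and the sulfone. After step 5 the chromene should be kept from strong acid, ultraviolet light and prolonged heating, which could open the C2–O1 bond and erode the configuration at C2.

**Steps most likely to fail**

Step 1. The addition–elimination may be slow at a carbon flanked by two ortho substituents, reversible hemiacetal formation may tie up the formyl activator, and the aldehyde may degrade during long exposure to base. Fallback, setting out from 2 and coming back at 4: the formyl group is turned into a nitrile, which is linear, strongly activating and cannot form a hemiacetal. Treatment of 2 with I2 and aqueous NH3 in THF should give 5-bromo-2-fluoro-3-methylbenzonitrile F1. Alkoxide 3 (KH, THF–DMPU) should then displace fluoride to give (S)-5-bromo-2-[(3,7-dimethylocta-1,6-dien-3-yl)oxy]-3-methylbenzonitrile F2. Reduction with i-Bu2AlH in toluene at −78 °C and buffered hydrolysis of the aldimine returns aldehyde 4.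

Step 5. Ring closure may be diverted onto the trisubstituted alkene (loss of isobutene, cyclopentene formation), or the catalyst may be held as a chelated ortho-alkoxybenzylidene so that conversion stalls. Fallback, setting out from 11 and coming back at 14: the competing alkene is deactivated before the ring is closed. SeO2/t-BuOOH oxidation of 11 under the conditions of step 6 should give (S,E)-6-{4-[(tert-butyldimethylsilyl)oxy]-2-methyl-6-vinylphenoxy}-2,6-dimethylocta-2,7-dien-1-ol F3. MnO2 then gives (S,E)-6-{4-[(tert-butyldimethylsilyl)oxy]-2-methyl-6-vinylphenoxy}-2,6-dimethylocta-2,7-dienal F4. Its electron-poor enal alkene does not take part in metathesis, so closure with RuCl2(=CHPh)(H2IMes)(PCy3) in CH2Cl2 can only form ring B and gives enal 14 directly.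

Step 18. Hydride may be delivered to the wrong allyl terminus (alkene transposition), or palladium may ionise allylic C–O bonds, including C2–O1 with loss of configuration. Fallback, setting out from 26 and coming back at 32: the terminus is built without a sulfone and without palladium. Alkylation of the lithium enolate of N-methoxy-N-methylacetamide (LDA, THF, −78 °C) with bromide 26 should give (4E,6S,7S,8E)-6,7-bis(TBSO)-11-Chr-N-methoxy-N,4,8-trimethylundeca-4,8-dienamide F5. i-Bu2AlH at −78 °C reduces it to (4E,6S,7S,8E)-6,7-bis(TBSO)-11-Chr-4,8-dimethylundeca-4,8-dienal F6. Wittig reaction with isopropylidenetriphenylphosphorane (from isopropyltriphenylphosphonium iodide and n-BuLi, THF, −78 °C → rt) installs C11'=C12' and gives 32.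

**Further compounds**
F1 | step 1 | 5-bromo-2-fluoro-3-methylbenzonitrile | Cc1cc(Br)cc(C#N)c1F
F2 | step 1 | (S)-5-bromo-2-[(3,7-dimethylocta-1,6-dien-3-yl)oxy]-3-methylbenzonitrile | CC(C)=CCC[C@@](Oc1c(C)cc(Br)cc1C#N)(C)C=C
F3 | step 5 | (S,E)-6-{4-[(tert-butyldimethylsilyl)oxy]-2-methyl-6-vinylphenoxy}-2,6-dimethylocta-2,7-dien-1-ol | OC/C(C)=C/CC[C@@](Oc1c(C)cc(O[Si](C)(C)C(C)(C)C)cc1C=C)(C)C=C
F4 | step 5 | (S,E)-6-{4-[(tert-butyldimethylsilyl)oxy]-2-methyl-6-vinylphenoxy}-2,6-dimethylocta-2,7-dienal | O=C/C(C)=C/CC[C@@](Oc1c(C)cc(O[Si](C)(C)C(C)(C)C)cc1C=C)(C)C=C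
F5 | step 18 | (4E,6S,7S,8E)-6,7-bis(TBSO)-11-Chr-N-methoxy-N,4,8-trimethylundeca-4,8-dienamide | CON(C)C(=O)CC/C(C)=C/[C@H](O[Si](C)(C)C(C)(C)C)[C@@H](O[Si](C)(C)C(C)(C)C)/C(C)=C/CC[C@@]1(C)C=Cc2cc(O[Si](C)(C)C(C)(C)C)cc(C)c2O1
F6 | step 18 | (4E,6S,7S,8E)-6,7-bis(TBSO)-11-Chr-4,8-dimethylundeca-4,8-dienal | O=CCC/C(C)=C/[C@H](O[Si](C)(C)C(C)(C)C)[C@@H](O[Si](C)(C)C(C)(C)C)/C(C)=C/CC[C@@]1(C)C=Cc2cc(O[Si](C)(C)C(C)(C)C)cc(C)c2O1
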